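**Retrosynthetic overview**

1. The target is guibourtinidol-(4α→6)-fisetinidol: an upper flavan (ring A benzo, ring B 4-hydroxyphenyl, ring C pyran) and a lower flavan (ring D benzo, ring E catechol, ring F pyran). The last C–C bond made is C4 (ring C)–C6 (ring D), by Friedel–Crafts attack of the free 7-phenol ring D of lower unit 14 on the C4 cation from flavan-3,4-diol 24, followed by hydrogenolysis of four benzyl ethers.
2. Lower unit: the 3-OH comes from a 3-CHO by Baeyer–Villiger oxidation with retention. Ring F is closed through its C2–C3 bond by an amine-catalysed enantioselective 1,5-hydride transfer/cyclisation of the flat, achiral enal 7 (three steps from 2,4-dihydroxybenzaldehyde). This one redox-neutral operation makes the C4 methylene, the C2–C3 bond, ring F and both stereocentres.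
3. Enabling feature: C2 of ring F is a benzylic C–H carbon held between the ring oxygen O1 and the electron-rich catechol ring E, and it lies 1,5 to C4. Opened at C2–C3 it is an ArO–CH2–Ar group whose hydride can pass to C4 of an ortho enal, after which C2 is an oxocarbenium carbon placed for attack by C3.
4. Upper unit: ring C comes from chalcone 19 by Juliá–Colonna epoxidation and phenol opening of the epoxide (O1–C2 bond) to trans-dihydroflavonol 23; NaBH4 then gives diol 24.
5. Order of ring formation: ring F (step 4), then ring C (step 10); rings A, B, D and E are bought as arenes; the two flavans are joined in step 12.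

Key step: step 4

Remark (assumption): the catalyst of step 4 is (2R,5R)-5-benzyl-2-tert-butyl-3-methylimidazolidin-4-one, CN1C(=O)[C@@H](Cc2ccccc2)N[C@H]1C(C)(C)C, used as its trifluoroacetate. Its sense of induction is assigned from the usual model (E-enamine turned away from the tert-butyl group, benzyl arm over one face, chair-like closure) and is not proven for this substrate; the (2S,5S) catalyst would be used if the opposite sense is found.

**Route**

Step 1
Reactants: 1 2,4-dihydroxybenzaldehyde; 2 4-methylbenzenesulfonyl chloride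
Product: 3 4-formyl-3-hydroxyphenyl 4-methylbenzenesulfonate
Conditions: TsCl (1.0 equiv), K2CO3, acetone, 0 °C to rt
Reagents that add atoms: 4-methylbenzenesulfonyl chloride (2), Cc1ccc(cc1)S(Cl)(=O)=O
Why: Chemoselective O-sulfonylation goes to the para hydroxyl because the ortho hydroxyl is hydrogen-bonded to the aldehyde, less acidic and more hindered; no stereocentre is formed.

Step 2
Reactants: 3 4-formyl-3-hydroxyphenyl 4-methylbenzenesulfonate; 4 4-(chloromethyl)-1,2-bis(benzyloxy)benzene
Product: 5 3-{[3,4-bis(benzyloxy)phenyl]methoxy}-4-formylphenyl 4-methylbenzenesulfonate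
Conditions: K2CO3, NaI (cat.), DMF, 60 °C
Reagents that add atoms: 4-(chloromethyl)-1,2-bis(benzyloxy)benzene (4), ClCc1ccc(OCc2ccccc2)c(OCc2ccccc2)c1
Why: Williamson ether synthesis on the remaining phenol with an activated benzylic chloride under iodide catalysis installs the O1–C2 bond and ring E, the aryl sulfonate being inert to carbonate.

Step 3
Reactants: 5 3-{[3,4-bis(benzyloxy)phenyl]methoxy}-4-formylphenyl 4-methylbenzenesulfonate; 6 (triphenylphosphoranylidene)acetaldehyde
Product: 7 3-{[3,4-bis(benzyloxy)phenyl]methoxy}-4-[(1E)-3-oxoprop-1-en-1-yl]phenyl 4-methylbenzenesulfonate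
Conditions: toluene, 80 °C
Reagents that add atoms: (triphenylphosphoranylidene)acetaldehyde (6), O=CC=P(c1ccccc1)(c1ccccc1)c1ccccc1
Why: Wittig olefination with a stabilised formylmethylene ylide should give the (E)-enal selectively, the sulfonate and benzyl ethers being inert.

Step 4
Reactants: 7 3-{[3,4-bis(benzyloxy)phenyl]methoxy}-4-[(1E)-3-oxoprop-1-en-1-yl]phenyl 4-methylbenzenesulfonate
Product: 11 (2S,3S)-2-[3,4-bis(benzyloxy)phenyl]-3-formyl-3,4-dihydro-2H-chromen-7-yl 4-methylbenzenesulfonate (2,3-trans), via iminium ion 8 (not isolated), via oxocarbenium enamine 9 (not isolated), via ring-closed iminium ion 10 (not isolated)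
Conditions: (2R,5R)-5-benzyl-2-tert-butyl-3-methylimidazolidin-4-one·CF3CO2H (20 mol %), ClCH2CH2Cl, 50 °C
Reagents that add atoms: none
Why: Proposed new method: condensation of 7 with the amine gives iminium ion 8, whose β-carbon (the future C4, on ring D) takes a hydride through a six-membered transition state from the ArO–CH2–Ar carbon (a C–H made hydridic by the ether oxygen and by the para-benzyloxy group of ring E) to give the aryloxocarbenium/enamine 9; the enamine carbon (future C3) then adds to the oxocarbenium carbon (future C2), forming the C2–C3 bond and closing ring F, and hydrolysis of 10 frees the catalyst. The closest known reaction types are the Lewis-acid-catalysed 1,5-hydride transfer/cyclisation of ortho-vinylaryl benzyl ethers to 2-arylchromans (racemic, doubly activated acceptors) and the secondary-amine-catalysed enantioselective 1,5-hydride transfer/cyclisation of enals carrying amine or cyclic-ether C–H donors; the proposal is their union. Ring F closes in a 6-endo-trig Mannich-type mode (exocyclic enamine onto the C=O+ bond). C3 is set by the catalyst, whose benzyl arm covers one face of the E-enamine so that the oxocarbenium carbon bonds to the open face; C2 is set relative to C3 by a chair-like transition state with ring E equatorial, which should give the 2,3-trans product, and any cis-aldehyde is expected to drain to trans by enamine-mediated epimerisation at C3 only. The step needs an electrophilic acceptor, a hydride shift from this one C–H and ring closure faster than hydrolysis of the oxocarbenium ion; the tosyloxy group para to the enal keeps ring D electron-poor, only the ArO–CH2 hydrogens are 1,5 to the β-carbon, and the para-benzyloxy group of ring E stabilises the oxocarbenium ion until the tethered enamine captures it.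

Step 5
Reactants: 11 (2S,3S)-2-[3,4-bis(benzyloxy)phenyl]-3-formyl-3,4-dihydro-2H-chromen-7-yl 4-methylbenzenesulfonate; 12 3-chloroperoxybenzoic acid
Product: 13 (2R,3S)-2-[3,4-bis(benzyloxy)phenyl]-3-(formyloxy)-3,4-dihydro-2H-chromen-7-yl 4-methylbenzenesulfonate
Conditions: mCPBA, CH2Cl2, 0 °C to rt
Reagents that add atoms: 3-chloroperoxybenzoic acid (12), OOC(=O)c1cccc(Cl)c1
Why: Baeyer–Villiger oxidation of the α-branched aldehyde, in which the secondary C3 migrates to oxygen with retention in the Criegee adduct, should turn the C3–CHO bond into the C3–O bond with the stereocentre intact (the descriptors change only through priority rules).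

Step 6
Reactants: 13 (2R,3S)-2-[3,4-bis(benzyloxy)phenyl]-3-(formyloxy)-3,4-dihydro-2H-chromen-7-yl 4-methylbenzenesulfonate
Product: 14 (2R,3S)-2-[3,4-bis(benzyloxy)phenyl]-3,4-dihydro-2H-chromene-3,7-diol (3',4'-di-O-benzylfisetinidol)
Conditions: KOH, MeOH–THF, 60 °C
Reagents that add atoms: none
Why: Saponification of the formate and hydroxide cleavage of the aryl sulfonate at sulfur free the 3- and 7-hydroxyls, and with the 4'-oxygen of ring E benzylated no quinone methide can form, so C2 should not epimerise.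

Step 7
Reactants: 15 1-[4-(benzyloxy)-2-hydroxyphenyl]ethan-1-one; 16 chloro(methoxy)methane
Product: 17 1-[4-(benzyloxy)-2-(methoxymethoxy)phenyl]ethan-1-one
Conditions: MOMCl, K2CO3, acetone, reflux
Reagents that add atoms: chloro(methoxy)methane (16), COCCl
Why: Williamson-type O-alkylation to the methoxymethyl ether masks the phenol so that the later chalcone and epoxide cannot cyclise prematurely.

Step 8
Reactants: 17 1-[4-(benzyloxy)-2-(methoxymethoxy)phenyl]ethan-1-one; 18 4-(benzyloxy)benzaldehyde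
Product: 19 (2E)-1-[4-(benzyloxy)-2-(methoxymethoxy)phenyl]-3-[4-(benzyloxy)phenyl]prop-2-en-1-one
Conditions: KOH, EtOH, rt
Reagents that add atoms: 4-(benzyloxy)benzaldehyde (18), O=Cc1ccc(OCc2ccccc2)cc1
Why: Claisen–Schmidt condensation of the methyl ketone with a non-enolisable aldehyde, followed by E1cB dehydration, should give the (E)-chalcone.

Step 9
Reactants: 19 (2E)-1-[4-(benzyloxy)-2-(methoxymethoxy)phenyl]-3-[4-(benzyloxy)phenyl]prop-2-en-1-one; 20 urea–hydrogen peroxide
Product: 21 [4-(benzyloxy)-2-(methoxymethoxy)phenyl]{(2R,3S)-3-[4-(benzyloxy)phenyl]oxiran-2-yl}methanone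
Conditions: poly-L-leucine, urea–H2O2, DBU, THF, rt
Reagents that add atoms: urea–hydrogen peroxide (20), NC(N)=O.OO (its hydrogen peroxide, OO, gives the epoxide oxygen)
Why: Juliá–Colonna epoxidation, a conjugate hydroperoxide addition and ring closure inside the helical poly-L-leucine, is known to give the (αR,βS) trans-epoxides of chalcones, so both stereocentres are set by the catalyst.

Step 10
Reactants: 21 [4-(benzyloxy)-2-(methoxymethoxy)phenyl]{(2R,3S)-3-[4-(benzyloxy)phenyl]oxiran-2-yl}methanone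
Product: 23 (2R,3R)-7-(benzyloxy)-2-[4-(benzyloxy)phenyl]-3-hydroxy-2,3-dihydro-4H-chromen-4-one, via phenol epoxide 22 (not isolated)
Conditions: HCl (conc., cat.), MeOH–THF, 55 °C
Reagents that add atoms: none
Why: Acidic acetal cleavage frees the phenol, which opens the epoxide at the benzylic carbon in a 6-endo mode with inversion (closing ring C), so the (βS) carbon becomes (2R) and the untouched α-carbon becomes (3R), the trans-dihydroflavonol also being the thermodynamic isomer.

Step 11
Reactants: 23 (2R,3R)-7-(benzyloxy)-2-[4-(benzyloxy)phenyl]-3-hydroxy-2,3-dihydro-4H-chromen-4-one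
Product: 24 (2R,3S,4R)-7-(benzyloxy)-2-[4-(benzyloxy)phenyl]-3,4-dihydro-2H-chromene-3,4-diol
Conditions: NaBH4, MeOH–THF, 0 °C
Reagents that add atoms: none
Why: Hydride reduction of the ketone by axial attack, as known for trans-dihydroflavonols, should give mainly the 2,3-trans-3,4-trans diol (the C4 centre is ionised in the next step, so its purity is not critical).

Step 12
Reactants: 24 (2R,3S,4R)-7-(benzyloxy)-2-[4-(benzyloxy)phenyl]-3,4-dihydro-2H-chromene-3,4-diol; 14 (2R,3S)-2-[3,4-bis(benzyloxy)phenyl]-3,4-dihydro-2H-chromene-3,7-diol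
Product: 26 (2R,3S,4R)-7-(benzyloxy)-2-[4-(benzyloxy)phenyl]-4-{(2R,3S)-2-[3,4-bis(benzyloxy)phenyl]-3,7-dihydroxy-3,4-dihydro-2H-chromen-6-yl}-3,4-dihydro-2H-chromen-3-ol, via flavan-4-yl cation 25 (not isolated)
Conditions: Yb(OTf)3 (10 mol %), CH2Cl2–THF, 0 °C to rt, 14 in excess (3 equiv)
Reagents that add atoms: none
Why: Friedel–Crafts alkylation (the flavan-3,4-diol/flavan-3-ol interflavanyl coupling): the Lewis acid ionises the C4 hydroxyl to cation 25, stabilised by the ring oxygen and the para 7-benzyloxy group, and the most nucleophilic arene present, ring D of 14 with its free 7-hydroxyl, should attack through C6 (para to the ring oxygen, less hindered than C8) on the face anti to the C3 hydroxyl, which sets the (4R) 3,4-trans centre.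

Step 13
Reactants: 26 (2R,3S,4R)-7-(benzyloxy)-2-[4-(benzyloxy)phenyl]-4-{(2R,3S)-2-[3,4-bis(benzyloxy)phenyl]-3,7-dihydroxy-3,4-dihydro-2H-chromen-6-yl}-3,4-dihydro-2H-chromen-3-ol
Product: 27 (2R,3S,4R)-4-[(2R,3S)-2-(3,4-dihydroxyphenyl)-3,7-dihydroxy-3,4-dihydro-2H-chromen-6-yl]-2-(4-hydroxyphenyl)-3,4-dihydro-2H-chromene-3,7-diol (CNP0243811.2)
Conditions: H2 (1 atm), Pd(OH)2/C, THF–MeOH, rt
Reagents that add atoms: none
Why: Hydrogenolysis of the four benzyl ethers over palladium dihydroxide on carbon under mild conditions, as used for proanthocyanidin deprotection, should leave the interflavanyl bond, the ring C–O bonds and all stereocentres untouched.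

**Compound list**

1 | 2,4-dihydroxybenzaldehyde | O=Cc1ccc(O)cc1O | starting material
2 | 4-methylbenzenesulfonyl chloride | Cc1ccc(cc1)S(Cl)(=O)=O | starting material
3 | 4-formyl-3-hydroxyphenyl 4-methylbenzenesulfonate | Cc1ccc(cc1)S(=O)(=O)Oc1ccc(C=O)c(O)c1 | intermediate
4 | 4-(chloromethyl)-1,2-bis(benzyloxy)benzene | ClCc1ccc(OCc2ccccc2)c(OCc2ccccc2)c1 | starting material
5 | 3-{[3,4-bis(benzyloxy)phenyl]methoxy}-4-formylphenyl 4-methylbenzenesulfonate | Cc1ccc(cc1)S(=O)(=O)Oc1ccc(C=O)c(OCc2ccc(OCc3ccccc3)c(OCc3ccccc3)c2)c1 | intermediate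
6 | (triphenylphosphoranylidene)acetaldehyde | O=CC=P(c1ccccc1)(c1ccccc1)c1ccccc1 | starting material
7 | 3-{[3,4-bis(benzyloxy)phenyl]methoxy}-4-[(1E)-3-oxoprop-1-en-1-yl]phenyl 4-methylbenzenesulfonate | Cc1ccc(cc1)S(=O)(=O)Oc1ccc(/C=C/C=O)c(OCc2ccc(OCc3ccccc3)c(OCc3ccccc3)c2)c1 | intermediate
8 | iminium ion of 7 with the imidazolidinone catalyst | CN1C(=O)[C@@H](Cc2ccccc2)[N+](=C/C=C/c2ccc(OS(=O)(=O)c3ccc(C)cc3)cc2OCc2ccc(OCc3ccccc3)c(OCc3ccccc3)c2)[C@H]1C(C)(C)C | intermediate
9 | aryloxocarbenium/enamine formed from 8 by 1,5-hydride shift | CN1C(=O)[C@@H](Cc2ccccc2)N(/C=C/Cc2ccc(OS(=O)(=O)c3ccc(C)cc3)cc2[O+]=Cc2ccc(OCc3ccccc3)c(OCc3ccccc3)c2)[C@H]1C(C)(C)C | intermediate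
10 | ring-closed iminium ion (catalyst-bound form of 11) | CN1C(=O)[C@@H](Cc2ccccc2)[N+](=C[C@H]2Cc3ccc(OS(=O)(=O)c4ccc(C)cc4)cc3O[C@@H]2c2ccc(OCc3ccccc3)c(OCc3ccccc3)c2)[C@H]1C(C)(C)C | intermediate
11 | (2S,3S)-2-[3,4-bis(benzyloxy)phenyl]-3-formyl-3,4-dihydro-2H-chromen-7-yl 4-methylbenzenesulfonate | Cc1ccc(cc1)S(=O)(=O)Oc1ccc2c(c1)O[C@H](c1ccc(OCc3ccccc3)c(OCc3ccccc3)c1)[C@@H](C=O)C2 | intermediate
12 | 3-chloroperoxybenzoic acid | OOC(=O)c1cccc(Cl)c1 | starting material
13 | (2R,3S)-2-[3,4-bis(benzyloxy)phenyl]-3-(formyloxy)-3,4-dihydro-2H-chromen-7-yl 4-methylbenzenesulfonate | Cc1ccc(cc1)S(=O)(=O)Oc1ccc2c(c1)O[C@H](c1ccc(OCc3ccccc3)c(OCc3ccccc3)c1)[C@@H](OC=O)C2 | intermediate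
14 | (2R,3S)-2-[3,4-bis(benzyloxy)phenyl]-3,4-dihydro-2H-chromene-3,7-diol | Oc1ccc2c(c1)O[C@H](c1ccc(OCc3ccccc3)c(OCc3ccccc3)c1)[C@@H](O)C2 | intermediate
15 | 1-[4-(benzyloxy)-2-hydroxyphenyl]ethan-1-one | CC(=O)c1ccc(OCc2ccccc2)cc1O | starting material
16 | chloro(methoxy)methane | COCCl | starting material
17 | 1-[4-(benzyloxy)-2-(methoxymethoxy)phenyl]ethan-1-one | CC(=O)c1ccc(OCc2ccccc2)cc1OCOC | intermediate
18 | 4-(benzyloxy)benzaldehyde | O=Cc1ccc(OCc2ccccc2)cc1 | starting material
19 | (2E)-1-[4-(benzyloxy)-2-(methoxymethoxy)phenyl]-3-[4-(benzyloxy)phenyl]prop-2-en-1-one | COCOc1cc(OCc2ccccc2)ccc1C(=O)/C=C/c1ccc(OCc2ccccc2)cc1 | intermediate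
20 | urea–hydrogen peroxide | NC(N)=O.OO | starting material
21 | [4-(benzyloxy)-2-(methoxymethoxy)phenyl]{(2R,3S)-3-[4-(benzyloxy)phenyl]oxiran-2-yl}methanone | COCOc1cc(OCc2ccccc2)ccc1C(=O)[C@@H]1O[C@H]1c1ccc(OCc2ccccc2)cc1 | intermediate
22 | [4-(benzyloxy)-2-hydroxyphenyl]{(2R,3S)-3-[4-(benzyloxy)phenyl]oxiran-2-yl}methanone | Oc1cc(OCc2ccccc2)ccc1C(=O)[C@@H]1O[C@H]1c1ccc(OCc2ccccc2)cc1 | intermediate
23 | (2R,3R)-7-(benzyloxy)-2-[4-(benzyloxy)phenyl]-3-hydroxy-2,3-dihydro-4H-chromen-4-one | c1ccccc1COc1ccc(cc1)[C@H]1Oc2cc(OCc3ccccc3)ccc2C(=O)[C@@H]1O | intermediate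
24 | (2R,3S,4R)-7-(benzyloxy)-2-[4-(benzyloxy)phenyl]-3,4-dihydro-2H-chromene-3,4-diol | c1ccccc1COc1ccc(cc1)[C@H]1Oc2cc(OCc3ccccc3)ccc2[C@@H](O)[C@@H]1O | intermediate
25 | (2R,3S)-7-(benzyloxy)-2-[4-(benzyloxy)phenyl]-3-hydroxy-3,4-dihydro-2H-chromen-4-ylium | c1ccccc1COc1ccc(cc1)[C@H]1Oc2cc(OCc3ccccc3)ccc2[CH+][C@@H]1O | intermediate
26 | (2R,3S,4R)-7-(benzyloxy)-2-[4-(benzyloxy)phenyl]-4-{(2R,3S)-2-[3,4-bis(benzyloxy)phenyl]-3,7-dihydroxy-3,4-dihydro-2H-chromen-6-yl}-3,4-dihydro-2H-chromen-3-ol | c1ccccc1COc1ccc([C@H]2Oc3cc(OCc4ccccc4)ccc3[C@@H](c3cc4c(cc3O)O[C@H](c3ccc(OCc5ccccc5)c(OCc5ccccc5)c3)[C@@H](O)C4)[C@@H]2O)cc1 | intermediate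
27 | (2R,3S,4R)-4-[(2R,3S)-2-(3,4-dihydroxyphenyl)-3,7-dihydroxy-3,4-dihydro-2H-chromen-6-yl]-2-(4-hydroxyphenyl)-3,4-dihydro-2H-chromene-3,7-diol | Oc1ccc([C@H]2Oc3cc(O)ccc3[C@@H](c3cc4c(cc3O)O[C@H](c3ccc(O)c(O)c3)[C@@H](O)C4)[C@@H]2O)cc1 | target

**Step count and risks**

Total step count: 13. Longest linear sequence: 8 steps (steps 1–6, then 12 and 13); the upper unit (steps 7–11) joins at step 12.

Steps most likely to fail:

Step 4 (proposed new method). The hydride shift may be too slow for a singly activated iminium acceptor. The oxocarbenium ion may be hydrolysed, with loss of the ring-E benzyl group, before ring closure. The facial selectivity may be low or opposite to the model. The fallback uses known chemistry, sets out from 3 and comes back at 11. Commercial 3,4-bis(benzyloxy)benzaldehyde (O=Cc1ccc(OCc2ccccc2)c(OCc2ccccc2)c1) is olefinated with ylide 6 to (2E)-3-[3,4-bis(benzyloxy)phenyl]prop-2-enal F1. Aldehydes 3 and F1 are then joined by the amine-catalysed oxa-Michael/aldol condensation of salicylaldehydes with cinnamaldehydes ((S)-2-[diphenyl(trimethylsilyloxy)methyl]pyrrolidine, 2-nitrobenzoic acid, toluene). This should give (2R)-2-[3,4-bis(benzyloxy)phenyl]-3-formyl-2H-chromen-7-yl 4-methylbenzenesulfonate F2, with C2 set by attack of the phenol on the open face of the iminium ion. Conjugate reduction of F2 with the Hantzsch ester (dibenzylammonium trifluoroacetate, THF) saturates C3–C4 and, after equilibration at C3, should give trans-aldehyde 11. In this fallback ring F is closed through O1–C2 and C3–C4 instead.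

Step 5. Hydrogen migration in the Criegee adduct may compete with C3 migration and over-oxidise the aldehyde to the carboxylic acid, and the peracid may attack ring E. The fallback sets out from 11 and comes back at 14. MeMgBr (THF, −78 °C) adds to 11 to give (2S,3R)-2-[3,4-bis(benzyloxy)phenyl]-3-(1-hydroxyethyl)-3,4-dihydro-2H-chromen-7-yl 4-methylbenzenesulfonate F3 (both carbinol epimers). Dess–Martin periodinane oxidises it to (2S,3S)-3-acetyl-2-[3,4-bis(benzyloxy)phenyl]-3,4-dihydro-2H-chromen-7-yl 4-methylbenzenesulfonate F4. Baeyer–Villiger oxidation of this methyl ketone with mCPBA (secondary alkyl migrates in preference to methyl, with retention) gives (2R,3S)-3-acetoxy-2-[3,4-bis(benzyloxy)phenyl]-3,4-dihydro-2H-chromen-7-yl 4-methylbenzenesulfonate F5. Under the conditions of step 6, F5 gives 14.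

Step 12. The cation may be attacked with poor facial selectivity at C4 (3,4-cis isomer) or through C8; it may also self-condense with ring A of a second molecule of 24, or be captured at oxygen. The fallback is the classical free-phenol condensation; it sets out from 23 and 14 and comes back at 27. Hydrogenolysis of 23 (H2, Pd/C, EtOAc–MeOH) gives (2R,3R)-3,7-dihydroxy-2-(4-hydroxyphenyl)-2,3-dihydro-4H-chromen-4-one F6. NaBH4 in MeOH reduces it to (2R,3S,4R)-2-(4-hydroxyphenyl)-3,4-dihydro-2H-chromene-3,4,7-triol F7. Hydrogenolysis of 14 gives (2R,3S)-2-(3,4-dihydroxyphenyl)-3,4-dihydro-2H-chromene-3,7-diol F8. F7 and an excess of F8 are condensed in 0.1 M aqueous HCl at rt, where the C4 cation forms reversibly and is captured by the resorcinol-type ring D at C6. Target 27 is then separated from the 3,4-cis isomer on Sephadex LH-20.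

**Further compounds**

F1 | step 4 | (2E)-3-[3,4-bis(benzyloxy)phenyl]prop-2-enal | O=C/C=C/c1ccc(OCc2ccccc2)c(OCc2ccccc2)c1
F2 | step 4 | (2R)-2-[3,4-bis(benzyloxy)phenyl]-3-formyl-2H-chromen-7-yl 4-methylbenzenesulfonate | Cc1ccc(cc1)S(=O)(=O)Oc1ccc2c(c1)O[C@H](c1ccc(OCc3ccccc3)c(OCc3ccccc3)c1)C(C=O)=C2
F3 | step 5 | (2S,3R)-2-[3,4-bis(benzyloxy)phenyl]-3-(1-hydroxyethyl)-3,4-dihydro-2H-chromen-7-yl 4-methylbenzenesulfonate | Cc1ccc(cc1)S(=O)(=O)Oc1ccc2c(c1)O[C@H](c1ccc(OCc3ccccc3)c(OCc3ccccc3)c1)[C@@H](C(C)O)C2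
F4 | step 5 | (2S,3S)-3-acetyl-2-[3,4-bis(benzyloxy)phenyl]-3,4-dihydro-2H-chromen-7-yl 4-methylbenzenesulfonate | Cc1ccc(cc1)S(=O)(=O)Oc1ccc2c(c1)O[C@H](c1ccc(OCc3ccccc3)c(OCc3ccccc3)c1)[C@@H](C(C)=O)C2
F5 | step 5 | (2R,3S)-3-acetoxy-2-[3,4-bis(benzyloxy)phenyl]-3,4-dihydro-2H-chromen-7-yl 4-methylbenzenesulfonate | Cc1ccc(cc1)S(=O)(=O)Oc1ccc2c(c1)O[C@H](c1ccc(OCc3ccccc3)c(OCc3ccccc3)c1)[C@@H](OC(C)=O)C2
F6 | step 12 | (2R,3R)-3,7-dihydroxy-2-(4-hydroxyphenyl)-2,3-dihydro-4H-chromen-4-one | Oc1ccc(cc1)[C@H]1Oc2cc(O)ccc2C(=O)[C@@H]1O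
F7 | step 12 | (2R,3S,4R)-2-(4-hydroxyphenyl)-3,4-dihydro-2H-chromene-3,4,7-triol | Oc1ccc(cc1)[C@H]1Oc2cc(O)ccc2[C@@H](O)[C@@H]1O
F8 | step 12 | (2R,3S)-2-(3,4-dihydroxyphenyl)-3,4-dihydro-2H-chromene-3,7-diol | Oc1ccc2c(c1)O[C@H](c1ccc(O)c(O)c1)[C@@H](O)C2
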